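(The earlier runs and the new flask were generated by integration for an exercise, and the scatter is random.)

The small alder charge shows how the starting material divides, and the next decision hangs on that: do you go up to the east charge, 5.00 times the south-east one, or stay small? The held gas level is 4.50% of the south-east charge but 0.900% of the east charge, so the worry is that a big charge loses target to isomer of the product.

common to all: gas 0.36 mM (held)
- alder: starting material 8.8 mM; run made earlier
- south-east: starting material 8.0 mM; time 30 min
- west: starting material 12 mM; time 30 min
- north-west: starting material 15 mM; time 30 min
- south: starting material 25 mM; time 30 min
- east: starting material 40 mM; time 30 min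

alder run (percent of the starting material charged)

| time / min | target / % | isomer of the product / % | starting material / % |
|---|---|---|---|
| 1.33 | 3.4 | 0.5 | 97.0 |
| 2.50 | 5.4 | 2.4 | 91.1 |
| 5.00 | 13.8 | 1.8 | 83.5 |
| 10.0 | 25.6 | 4.2 | 68.4 |
| 20.0 | 46.7 | 8.8 | 45.0 |

(each reading ± 1 percentage point)

- the earlier runs were read with a standard deviation of 1 percentage point
- at the start none of the gas is in solution
- "hardly changes" means that all values lie within two and a half points (for a concentration: within two and a half percent of the largest)

* share of target in all that became target or isomer of the product for south-east, west, north-west, south, east, in this order
* how the row runs (falls all the way / rises, then falls / falls, then rises / hardly changes / rises all the way)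

The alder run gives the number to carry. At 20.0 min it holds 46.7% target and 8.8% isomer of the product, so the split is 84.1%; by the split I mean the share of target in what has become target or isomer of the product, the selectivity. At 10.0 min the same sum gives 85.9%. Between those readings the starting material falls from 68.4% to 45.0% of the charge, and with a scatter of 1 percentage point on each reading I see no trend in that gap. East lies well beyond what alder covers, so this is a bet, but I would charge it and expect the split at each point of the row.

The forecast says much the same, with 84.5% at each point, a little above my split, and a row that hardly changes. Its ground is that “both channels appear to have the same order in starting material”.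

The flask gives 87.2% for south-east and 87.0% for east, and the row hardly changes.

    starting material ⇌ tight pair (K = 0.00150, k = 0.0660 min⁻¹)
    tight pair ⇌ loose pair (K = 0.260, k = 740 min⁻¹)
    reagent + tight pair → target (k = 4.00 × 10⁵ M⁻¹ min⁻¹)
    reagent + loose pair → isomer of the product (k = 2.30 × 10⁵ M⁻¹ min⁻¹)
    gas ⇌ reagent, rate k5*(csat - [reagent]) (kL = 1.30 min⁻¹)

Carry the split over. By 30.0 min east turned over 32.8% of its charge, so the split says 27.6% as target, and east holds 28.4%. South-east turned over 73.4%, so it says 61.7%, and south-east holds 64.0%. At 30.0 min reagent stands at 8.44% of the gas level in east against 76.9% in south-east, yet the share stays, because loose pair runs back to tight pair: with that backward run taken away, the east share falls from 87.0% to 0.0602%.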